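**Retrosynthetic overview**
- Both oxazoles are cut last and together: target ⇒ macrocyclic bis(β-acyloxy aldehyde) + 2 TosMIC (double van Leusen annulation, two rings in one operation).
- The 20-membered ring is cut at one C(sp2)–C(sp3) bond next to a dienoate (macrocyclic B-alkyl Suzuki); the other such bond is cut by an intermolecular B-alkyl Suzuki and both ester C–O bonds by acylation.
- This leaves one homoallylic alcohol used twice (syn Me/OH pair from a Brown (Z)-crotylboration of 3,3-diethoxypropanal) and two (2Z,4Z)-5-iodo-dienoic acids (with and without 2-methyl) from (Z)-3-iodoacrolein by Still–Gennari olefination.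
- Ring order: macrocycle first, then the two oxazole rings simultaneously in the last step; the diethyl acetals that carry the future oxazole C5 carbons are the only masking groups.

Assumption: the SMILES is read literally, so both dienoates are (2Z,4Z) and all four sp3 stereocentres are R (methyl and acyloxy syn in each half).

**Route**

Step 1
Reactants: 1 ethyl 3,3-diethoxypropanoate
Product: 2 3,3-diethoxypropanal
Conditions: i-Bu2AlH (1.05 equiv), CH2Cl2, −78 °C, 1 h; MeOH, then aq. KNaC4H4O6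
Reagents that add atoms: none
Why: Partial ester reduction with a hindered aluminium hydride at −78 °C (i-Bu2AlH reduction) stops at the aldehyde, which is released only on aqueous work-up; no stereocentre is formed.

Step 2
Reactants: 2 3,3-diethoxypropanal
Product: 3 (3R,4R)-1,1-diethoxy-4-methylhex-5-en-3-ol
Conditions: cis-2-butene, KOt-Bu, n-BuLi, THF, −78 to −45 °C; (−)-Ipc2BOMe [from (+)-α-pinene], −78 °C; BF3·OEt2 (1.2 equiv); then 2, −78 °C, 3 h; NaOH, H2O2, rt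
Reagents that add atoms: cis-2-butene, C/C=C\C
Why: Brown asymmetric crotylboration: the (Z)-crotylborane reacts through a closed chair transition state so that Z geometry gives the 3,4-syn pair, and the isopinocampheyl groups derived from (+)-α-pinene direct attack to the aldehyde face that gives 3R and therefore 4R.

Step 3
Reactants: 4 ethyl (2Z)-3-iodoprop-2-enoate
Product: 5 (2Z)-3-iodoprop-2-enal
Conditions: i-Bu2AlH (1.0 equiv), CH2Cl2, −78 °C, 30 min; cold aq. KNaC4H4O6; crude solution used at once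
Reagents that add atoms: none
Why: Low-temperature i-Bu2AlH partial reduction of the ester gives the configurationally labile (Z)-enal, which is kept cold and used immediately so that the Z geometry present in 4 is retained.

Step 4
Reactants: 5 (2Z)-3-iodoprop-2-enal
Product: 6 ethyl (2Z,4Z)-5-iodo-2-methylpenta-2,4-dienoate
Conditions: (CF3CH2O)2P(O)CH(CH3)CO2Et, KN(SiMe3)2, 18-crown-6, THF, −78 °C, 2 h
Reagents that add atoms: ethyl 2-[bis(2,2,2-trifluoroethoxy)phosphoryl]propanoate, CCOC(=O)C(C)P(=O)(OCC(F)(F)F)OCC(F)(F)F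
Why: Still–Gennari variant of the Horner–Wadsworth–Emmons olefination: the electron-poor phosphonate with a crown-separated potassium counter-ion eliminates fast from the kinetic adduct and gives the trisubstituted 2Z alkene, while the 4Z iodoalkene is not touched at −78 °C.

Step 5
Reactants: 6 ethyl (2Z,4Z)-5-iodo-2-methylpenta-2,4-dienoate
Product: 7 (2Z,4Z)-5-iodo-2-methylpenta-2,4-dienoic acid
Conditions: LiOH·H2O, THF/H2O (3:1), 0 °C to rt; 1 M HCl to pH 3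
Reagents that add atoms: lithium hydroxide, [Li+].[OH-]
Why: Ester saponification at the acyl carbon leaves the alkenyl iodide and both Z alkenes unchanged, because the carboxylate formed is no longer a Michael acceptor.

Step 6
Reactants: 5 (2Z)-3-iodoprop-2-enal
Product: 8 methyl (2Z,4Z)-5-iodopenta-2,4-dienoate
Conditions: (CF3CH2O)2P(O)CH2CO2Me, KN(SiMe3)2, 18-crown-6, THF, −78 °C, 1 h
Reagents that add atoms: methyl 2-[bis(2,2,2-trifluoroethoxy)phosphoryl]acetate, COC(=O)CP(=O)(OCC(F)(F)F)OCC(F)(F)F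
Why: Still–Gennari olefination under kinetic control gives the new 2Z alkene next to the preserved 4Z iodoalkene.

Step 7
Reactants: 8 methyl (2Z,4Z)-5-iodopenta-2,4-dienoate
Product: 9 (2Z,4Z)-5-iodopenta-2,4-dienoic acid
Conditions: LiOH·H2O, THF/H2O (3:1), 0 °C, 2 h; 1 M HCl to pH 3
Reagents that add atoms: lithium hydroxide, [Li+].[OH-]
Why: Mild saponification of the methyl ester, as in step 5, without change of alkene geometry.

Step 8
Reactants: 3 (3R,4R)-1,1-diethoxy-4-methylhex-5-en-3-ol, 7 (2Z,4Z)-5-iodo-2-methylpenta-2,4-dienoic acid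
Product: 10 (3R,4R)-1,1-diethoxy-4-methylhex-5-en-3-yl (2Z,4Z)-5-iodo-2-methylpenta-2,4-dienoate
Conditions: DIC, DMAP (10 mol %), CH2Cl2, −20 to 0 °C
Reagents that add atoms: none
Why: Steglich esterification (carbodiimide activation with catalytic DMAP) acylates the secondary alcohol with retention at C3, the low temperature, small amount of DMAP and α-methyl group limiting Z to E isomerisation of the acyl donor.

Step 9
Reactants: 3 (3R,4R)-1,1-diethoxy-4-methylhex-5-en-3-ol, 10 (3R,4R)-1,1-diethoxy-4-methylhex-5-en-3-yl (2Z,4Z)-5-iodo-2-methylpenta-2,4-dienoate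
Product: 12 (3R,4R)-1,1-diethoxy-4-methylhex-5-en-3-yl (2Z,4Z,8R,9R)-11,11-diethoxy-9-hydroxy-2,8-dimethylundeca-2,4-dienoate, via bis(9-BBN) adduct 11 (not isolated)
Conditions: 3 (1.3 equiv), 9-BBN (2.9 equiv), THF, 0 °C to rt, 4 h; aq. Cs2CO3 (3 M), 20 min; then 10, Pd(dppf)Cl2 (8 mol %), AsPh3 (8 mol %), DMF, rt, 12 h
Reagents that add atoms: none
Why: B-alkyl Suzuki–Miyaura coupling: 9-BBN masks the hydroxyl as its borinate and adds anti-Markovnikov to the terminal alkene of 3, and the alkylborane 11 couples with the alkenyl iodide of 10 with retention of the 4Z geometry while the vinyl group of 10 is inert; no stereocentre is touched.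

Step 10
Reactants: 12 (3R,4R)-1,1-diethoxy-4-methylhex-5-en-3-yl (2Z,4Z,8R,9R)-11,11-diethoxy-9-hydroxy-2,8-dimethylundeca-2,4-dienoate, 9 (2Z,4Z)-5-iodopenta-2,4-dienoic acid
Product: 13 (3R,4R)-1,1-diethoxy-4-methylhex-5-en-3-yl (2Z,4Z,8R,9R)-11,11-diethoxy-9-{[(2Z,4Z)-5-iodopenta-2,4-dienoyl]oxy}-2,8-dimethylundeca-2,4-dienoate
Conditions: DIC, DMAP (10 mol %), CH2Cl2, −20 to 0 °C
Reagents that add atoms: none
Why: Steglich esterification of the free C9 hydroxyl with retention of configuration, under the same low-temperature conditions as step 8.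

Step 11
Reactants: 13 (3R,4R)-1,1-diethoxy-4-methylhex-5-en-3-yl (2Z,4Z,8R,9R)-11,11-diethoxy-9-{[(2Z,4Z)-5-iodopenta-2,4-dienoyl]oxy}-2,8-dimethylundeca-2,4-dienoate
Product: 15 (3Z,5Z,9R,10R,13Z,15Z,19R,20R)-10,20-bis(2,2-diethoxyethyl)-3,9,19-trimethyl-1,11-dioxacycloicosa-3,5,13,15-tetraene-2,12-dione, via alkyl-9-BBN borane 14 (not isolated)
Conditions: 9-BBN (1.5 equiv), THF, rt, 3 h; then syringe-pump addition (12 h) to Pd(dppf)Cl2 (20 mol %), AsPh3 (20 mol %), Cs2CO3 (5 equiv), DMF/THF/H2O (10:1:1), 45 °C, final 1 mM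
Reagents that add atoms: none
Why: Macrocyclic B-alkyl Suzuki–Miyaura coupling: 9-BBN hydroborates only the single terminal alkene, and slow addition of 14 to the zerovalent palladium catalyst at high dilution closes the 20-membered ring at the sp2–sp3 bond with retention of alkene geometry.

Step 12
Reactants: 15 (3Z,5Z,9R,10R,13Z,15Z,19R,20R)-10,20-bis(2,2-diethoxyethyl)-3,9,19-trimethyl-1,11-dioxacycloicosa-3,5,13,15-tetraene-2,12-dione
Product: 16 2,2'-[(3Z,5Z,9R,10R,13Z,15Z,19R,20R)-3,9,19-trimethyl-2,12-dioxo-1,11-dioxacycloicosa-3,5,13,15-tetraene-10,20-diyl]diacetaldehyde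
Conditions: TFA/H2O/CH2Cl2 (1:1:8), 0 °C to rt, 2 h; crude dialdehyde used at once
Reagents that add atoms: water, O
Why: Acid-catalysed acetal hydrolysis through oxocarbenium ions unmasks both aldehydes under conditions in which β-acyloxy aldehydes do not eliminate and the lactones and Z,Z-dienes are stable.

Step 13
Reactants: 16 2,2'-[(3Z,5Z,9R,10R,13Z,15Z,19R,20R)-3,9,19-trimethyl-2,12-dioxo-1,11-dioxacycloicosa-3,5,13,15-tetraene-10,20-diyl]diacetaldehyde
Product: 18 (3Z,5Z,9R,10R,13Z,15Z,19R,20R)-3,9,19-trimethyl-10,20-bis(1,3-oxazol-5-ylmethyl)-1,11-dioxacycloicosa-3,5,13,15-tetraene-2,12-dione, via bis(4-tosyl-2-oxazoline) 17 (not isolated)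
Conditions: TosMIC (2.3 equiv), K3PO4 (4.5 equiv), i-PrOH/DME (1:1), 0 °C, 2 h; then 60 °C, 4 h
Reagents that add atoms: TosMIC (p-toluenesulfonylmethyl isocyanide), [C-]#[N+]CS(=O)(=O)c1ccc(C)cc1
Why: Double van Leusen oxazole synthesis: the TosMIC anion adds to each aldehyde faster than the weak heterogeneous base can enolise it, ring closure of the alkoxide onto the isocyanide gives 17, and loss of p-toluenesulfinic acid on warming aromatises both rings in the same operation to the 5-substituted oxazoles, the hindered alcohol sparing the lactones and no stereocentre being touched.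

**Compound list**

1 | ethyl 3,3-diethoxypropanoate | CCOC(=O)CC(OCC)OCC | starting material
2 | 3,3-diethoxypropanal | O=CCC(OCC)OCC | intermediate
3 | (3R,4R)-1,1-diethoxy-4-methylhex-5-en-3-ol | C=C[C@@H](C)[C@@H](CC(OCC)OCC)O | intermediate
4 | ethyl (2Z)-3-iodoprop-2-enoate | CCOC(=O)/C=C\I | starting material
5 | (2Z)-3-iodoprop-2-enal | O=C/C=C\I | intermediate
6 | ethyl (2Z,4Z)-5-iodo-2-methylpenta-2,4-dienoate | CCOC(=O)/C(C)=C\C=C/I | intermediate
7 | (2Z,4Z)-5-iodo-2-methylpenta-2,4-dienoic acid | OC(=O)/C(C)=C\C=C/I | intermediate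
8 | methyl (2Z,4Z)-5-iodopenta-2,4-dienoate | COC(=O)/C=C\C=C/I | intermediate
9 | (2Z,4Z)-5-iodopenta-2,4-dienoic acid | OC(=O)/C=C\C=C/I | intermediate
10 | (3R,4R)-1,1-diethoxy-4-methylhex-5-en-3-yl (2Z,4Z)-5-iodo-2-methylpenta-2,4-dienoate | C=C[C@@H](C)[C@@H](CC(OCC)OCC)OC(=O)/C(C)=C\C=C/I | intermediate
11 | 9-{[(3R,4R)-6-(9-borabicyclo[3.3.1]nonan-9-yl)-1,1-diethoxy-4-methylhexan-3-yl]oxy}-9-borabicyclo[3.3.1]nonane | B1(C2CCCC1CCC2)CC[C@@H](C)[C@@H](CC(OCC)OCC)OB1C2CCCC1CCC2 | intermediate (not isolated)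
12 | (3R,4R)-1,1-diethoxy-4-methylhex-5-en-3-yl (2Z,4Z,8R,9R)-11,11-diethoxy-9-hydroxy-2,8-dimethylundeca-2,4-dienoate | C=C[C@@H](C)[C@@H](CC(OCC)OCC)OC(=O)/C(C)=C\C=C/CC[C@@H](C)[C@@H](CC(OCC)OCC)O | intermediate
13 | (3R,4R)-1,1-diethoxy-4-methylhex-5-en-3-yl (2Z,4Z,8R,9R)-11,11-diethoxy-9-{[(2Z,4Z)-5-iodopenta-2,4-dienoyl]oxy}-2,8-dimethylundeca-2,4-dienoate | C=C[C@@H](C)[C@@H](CC(OCC)OCC)OC(=O)/C(C)=C\C=C/CC[C@@H](C)[C@@H](CC(OCC)OCC)OC(=O)/C=C\C=C/I | intermediate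
14 | (3R,4R)-6-(9-borabicyclo[3.3.1]nonan-9-yl)-1,1-diethoxy-4-methylhexan-3-yl (2Z,4Z,8R,9R)-11,11-diethoxy-9-{[(2Z,4Z)-5-iodopenta-2,4-dienoyl]oxy}-2,8-dimethylundeca-2,4-dienoate | B1(C2CCCC1CCC2)CC[C@@H](C)[C@@H](CC(OCC)OCC)OC(=O)/C(C)=C\C=C/CC[C@@H](C)[C@@H](CC(OCC)OCC)OC(=O)/C=C\C=C/I | intermediate (not isolated)
15 | (3Z,5Z,9R,10R,13Z,15Z,19R,20R)-10,20-bis(2,2-diethoxyethyl)-3,9,19-trimethyl-1,11-dioxacycloicosa-3,5,13,15-tetraene-2,12-dione | C/C1=C/C=C\CC[C@@H](C)[C@@H](CC(OCC)OCC)OC(=O)/C=C\C=C/CC[C@@H](C)[C@@H](CC(OCC)OCC)OC1=O | intermediate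
16 | 2,2'-[(3Z,5Z,9R,10R,13Z,15Z,19R,20R)-3,9,19-trimethyl-2,12-dioxo-1,11-dioxacycloicosa-3,5,13,15-tetraene-10,20-diyl]diacetaldehyde | C/C1=C/C=C\CC[C@@H](C)[C@@H](CC=O)OC(=O)/C=C\C=C/CC[C@@H](C)[C@@H](CC=O)OC1=O | intermediate
17 | (3Z,5Z,9R,10R,13Z,15Z,19R,20R)-3,9,19-trimethyl-10,20-bis{[4-(4-methylbenzenesulfonyl)-4,5-dihydro-1,3-oxazol-5-yl]methyl}-1,11-dioxacycloicosa-3,5,13,15-tetraene-2,12-dione (oxazoline centres unassigned) | C/C1=C/C=C\CC[C@@H](C)[C@@H](CC2OC=NC2S(=O)(=O)c2ccc(C)cc2)OC(=O)/C=C\C=C/CC[C@@H](C)[C@@H](CC2OC=NC2S(=O)(=O)c2ccc(C)cc2)OC1=O | intermediate (not isolated)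
18 | (3Z,5Z,9R,10R,13Z,15Z,19R,20R)-3,9,19-trimethyl-10,20-bis(1,3-oxazol-5-ylmethyl)-1,11-dioxacycloicosa-3,5,13,15-tetraene-2,12-dione | C/C1=C/C=C\CC[C@@H](C)[C@@H](Cc2cnco2)OC(=O)/C=C\C=C/CC[C@@H](C)[C@@H](Cc2cnco2)OC1=O | target

**Step count and risks**

Total step count: 13. Longest linear sequence: 9 steps (4 → 5 → 6 → 7 → 10 → 12 → 13 → 15 → 16 → 18).

The three steps most likely to fail:

Step 13. Both aldehydes of 16 carry an acyloxy group in the β-position, so base can trigger E1cB loss of the dienoate or attack the lactones before TosMIC has added. The fallback makes the oxazoles one at a time before any ester exists; it sets out from 3 and comes back to the route at 18. Hydrolysis of the acetal of 3 (AcOH/H2O/THF) gives (3R,4R)-3-hydroxy-4-methylhex-5-enal F1, whose β-hydroxyl is a poor leaving group. TosMIC with K2CO3 in MeOH converts it into (2R,3R)-3-methyl-1-(1,3-oxazol-5-yl)pent-4-en-2-ol F2. Acylation of F2 with 7 (DIC, DMAP) gives (2R,3R)-3-methyl-1-(1,3-oxazol-5-yl)pent-4-en-2-yl (2Z,4Z)-5-iodo-2-methylpenta-2,4-dienoate F3. A second portion of F2 with 9-BBN gives the bis(9-BBN) adduct F4, which is coupled with F3 (Pd(dppf)Cl2, AsPh3, Cs2CO3) to the hydroxy ester (2R,3R)-3-methyl-1-(1,3-oxazol-5-yl)pent-4-en-2-yl (2Z,4Z,8R,9R)-9-hydroxy-2,8-dimethyl-10-(1,3-oxazol-5-yl)deca-2,4-dienoate F5. Acylation with 9 gives the iodide (2R,3R)-3-methyl-1-(1,3-oxazol-5-yl)pent-4-en-2-yl (2Z,4Z,8R,9R)-9-{[(2Z,4Z)-5-iodopenta-2,4-dienoyl]oxy}-2,8-dimethyl-10-(1,3-oxazol-5-yl)deca-2,4-dienoate F6. Hydroboration gives the alkyl-9-BBN borane F7, and its ring closure under the conditions of step 11 gives 18 directly.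

Step 11. Closing a 20-membered ring by sp3–sp2 coupling competes with oligomerisation, protodeboronation and β-hydride loss. The fallback closes the ring at an ester bond instead; it sets out from 12 and 8 and comes back at 15. 12 with 9-BBN gives the bis(9-BBN) adduct F8, which couples with the methyl ester 8 (Pd(dppf)Cl2, AsPh3, Cs2CO3) to methyl (2Z,4Z,8R,9R)-11,11-diethoxy-9-{[(2Z,4Z,8R,9R)-11,11-diethoxy-9-hydroxy-2,8-dimethylundeca-2,4-dienoyl]oxy}-8-methylundeca-2,4-dienoate F9. Me3SnOH cleaves only the unhindered methyl ester and gives the seco acid (2Z,4Z,8R,9R)-11,11-diethoxy-9-{[(2Z,4Z,8R,9R)-11,11-diethoxy-9-hydroxy-2,8-dimethylundeca-2,4-dienoyl]oxy}-8-methylundeca-2,4-dienoic acid F10. Shiina macrolactonisation (2-methyl-6-nitrobenzoic anhydride, DMAP, Et3N, CH2Cl2, 1 mM) then gives 15.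

Step 8 (the same operation recurs in step 10). Activating a (2Z,4Z)-dienoic acid in the presence of DMAP can isomerise the 2Z alkene. The fallback activates the alcohol instead of the acid and inverts it; it sets out from 2 and comes back at 10. Crotylboration of 2 with the (E)-crotylborane from trans-2-butene and (+)-Ipc2BOMe gives the anti alcohol (3S,4R)-1,1-diethoxy-4-methylhex-5-en-3-ol F11. Mitsunobu esterification with 7 (PPh3, DIAD, toluene, 0 °C) inverts C3 and gives 10 without any acyl activation. If step 10 shows the same isomerisation, F11 also replaces 3 in step 9: its bis(9-BBN) adduct F12 couples with 10 to the C9 epimer (3R,4R)-1,1-diethoxy-4-methylhex-5-en-3-yl (2Z,4Z,8R,9S)-11,11-diethoxy-9-hydroxy-2,8-dimethylundeca-2,4-dienoate F13, and Mitsunobu esterification with 9 comes back at 13.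

**Further compounds**

F1 | step 13 | (3R,4R)-3-hydroxy-4-methylhex-5-enal | C=C[C@@H](C)[C@@H](CC=O)O
F2 | step 13 | (2R,3R)-3-methyl-1-(1,3-oxazol-5-yl)pent-4-en-2-ol | C=C[C@@H](C)[C@@H](Cc1cnco1)O
F3 | step 13 | (2R,3R)-3-methyl-1-(1,3-oxazol-5-yl)pent-4-en-2-yl (2Z,4Z)-5-iodo-2-methylpenta-2,4-dienoate | C=C[C@@H](C)[C@@H](Cc1cnco1)OC(=O)/C(C)=C\C=C/I
F4 | step 13 | 5-{(2R,3R)-5-(9-borabicyclo[3.3.1]nonan-9-yl)-2-[(9-borabicyclo[3.3.1]nonan-9-yl)oxy]-3-methylpentyl}-1,3-oxazole | B1(C2CCCC1CCC2)CC[C@@H](C)[C@@H](Cc1cnco1)OB1C2CCCC1CCC2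
F5 | step 13 | (2R,3R)-3-methyl-1-(1,3-oxazol-5-yl)pent-4-en-2-yl (2Z,4Z,8R,9R)-9-hydroxy-2,8-dimethyl-10-(1,3-oxazol-5-yl)deca-2,4-dienoate | C=C[C@@H](C)[C@@H](Cc1cnco1)OC(=O)/C(C)=C\C=C/CC[C@@H](C)[C@@H](Cc1cnco1)O
F6 | step 13 | (2R,3R)-3-methyl-1-(1,3-oxazol-5-yl)pent-4-en-2-yl (2Z,4Z,8R,9R)-9-{[(2Z,4Z)-5-iodopenta-2,4-dienoyl]oxy}-2,8-dimethyl-10-(1,3-oxazol-5-yl)deca-2,4-dienoate | C=C[C@@H](C)[C@@H](Cc1cnco1)OC(=O)/C(C)=C\C=C/CC[C@@H](C)[C@@H](Cc1cnco1)OC(=O)/C=C\C=C/I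
F7 | step 13 | (2R,3R)-5-(9-borabicyclo[3.3.1]nonan-9-yl)-3-methyl-1-(1,3-oxazol-5-yl)pentan-2-yl (2Z,4Z,8R,9R)-9-{[(2Z,4Z)-5-iodopenta-2,4-dienoyl]oxy}-2,8-dimethyl-10-(1,3-oxazol-5-yl)deca-2,4-dienoate | B1(C2CCCC1CCC2)CC[C@@H](C)[C@@H](Cc1cnco1)OC(=O)/C(C)=C\C=C/CC[C@@H](C)[C@@H](Cc1cnco1)OC(=O)/C=C\C=C/I
F8 | step 11 | (3R,4R)-6-(9-borabicyclo[3.3.1]nonan-9-yl)-1,1-diethoxy-4-methylhexan-3-yl (2Z,4Z,8R,9R)-9-[(9-borabicyclo[3.3.1]nonan-9-yl)oxy]-11,11-diethoxy-2,8-dimethylundeca-2,4-dienoate | B1(C2CCCC1CCC2)CC[C@@H](C)[C@@H](CC(OCC)OCC)OC(=O)/C(C)=C\C=C/CC[C@@H](C)[C@@H](CC(OCC)OCC)OB1C2CCCC1CCC2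
F9 | step 11 | methyl (2Z,4Z,8R,9R)-11,11-diethoxy-9-{[(2Z,4Z,8R,9R)-11,11-diethoxy-9-hydroxy-2,8-dimethylundeca-2,4-dienoyl]oxy}-8-methylundeca-2,4-dienoate | COC(=O)/C=C\C=C/CC[C@@H](C)[C@@H](CC(OCC)OCC)OC(=O)/C(C)=C\C=C/CC[C@@H](C)[C@@H](CC(OCC)OCC)O
F10 | step 11 | (2Z,4Z,8R,9R)-11,11-diethoxy-9-{[(2Z,4Z,8R,9R)-11,11-diethoxy-9-hydroxy-2,8-dimethylundeca-2,4-dienoyl]oxy}-8-methylundeca-2,4-dienoic acid | OC(=O)/C=C\C=C/CC[C@@H](C)[C@@H](CC(OCC)OCC)OC(=O)/C(C)=C\C=C/CC[C@@H](C)[C@@H](CC(OCC)OCC)O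
F11 | step 8 | (3S,4R)-1,1-diethoxy-4-methylhex-5-en-3-ol | C=C[C@@H](C)[C@H](CC(OCC)OCC)O
F12 | step 8 | 9-{[(3S,4R)-6-(9-borabicyclo[3.3.1]nonan-9-yl)-1,1-diethoxy-4-methylhexan-3-yl]oxy}-9-borabicyclo[3.3.1]nonane | B1(C2CCCC1CCC2)CC[C@@H](C)[C@H](CC(OCC)OCC)OB1C2CCCC1CCC2
F13 | step 8 | (3R,4R)-1,1-diethoxy-4-methylhex-5-en-3-yl (2Z,4Z,8R,9S)-11,11-diethoxy-9-hydroxy-2,8-dimethylundeca-2,4-dienoate | C=C[C@@H](C)[C@@H](CC(OCC)OCC)OC(=O)/C(C)=C\C=C/CC[C@@H](C)[C@H](CC(OCC)OCC)O
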